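**Retrosynthetic overview**

1. The formate and the two acetates go on last; the C6 carbinol comes from 1,2-reduction of a ring A enone (C6=O, C7=C8) in a cis-fused bicycle whose ring B (C8a–C1–C2–C3–C4–C4a) already carries the E C1=C11 alkylidene, the C3 oxygen and the C4 methyl.
2. Ring A (C4a–C5–C6–C7–C8–C8a) is never closed as a six-membered ring: it is made by enlarging the five-membered ring C4a–C5–C6–C8–C8a of a cis-hydrindane silyl enol ether, C7 with its methyl being inserted between C6 and C8 by chloro(methyl)carbene addition and electrocyclic opening of the cyclopropane.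
3. Enabling feature: ring A is a 2-methylcyclohex-2-en-1-ol in which the methyl-bearing sp2 carbon C7 lies between the oxygen-bearing C6 and the vinylic C8 bonded to the ring-fusion carbon C8a, which is exactly the carbon a halo(methyl)carbene delivers to a C6=C8 enol ether.
4. That enol ether, ring B and the alkene geometry arise together in a Ni-catalysed alkylative cyclisation of an alkynyl cyclopentenone (C1–C8a bond, CH3 from Me2Zn to C11, O6 silylated).
5. The cyclopentenone with C4a, C4 and C3 comes from (1S,4R)-cis-4-acetoxycyclopent-2-en-1-ol (Pd allylation with methyl Meldrum's acid, bridged lactone, Felkin propargylation); ring order: purchased cyclopentene, then ring B, then ring A by enlargement.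

Key step: step 9

Remark: locants C1–C8a (C11 = exocyclic alkene carbon, C12 = its CH2O carbon) are those of the target's octahydronaphthalene and are kept for every intermediate; 1 and 2 are taken to be purchasable in the stated form.

**Route**

Step 1
Reactants: 1 (1S,4R)-cis-4-acetoxycyclopent-2-en-1-ol; 2 2,2,5-trimethyl-1,3-dioxane-4,6-dione
Product: 3 5-[(1R,4S)-4-hydroxycyclopent-2-en-1-yl]-2,2,5-trimethyl-1,3-dioxane-4,6-dione
Conditions: Pd(PPh3)4 (2 mol %), Et3N (1.2 equiv), THF, 50 °C
Reagents that add atoms: none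
Why: Tsuji–Trost allylic alkylation, in which zerovalent palladium ionises the allylic acetate with inversion and the soft Meldrum's acid anion attacks the allyl terminus remote from the hydroxyl anti to the metal, so the C4a–C4 bond should form with net retention, cis to the C6 hydroxyl.

Step 2
Reactants: 3 5-[(1R,4S)-4-hydroxycyclopent-2-en-1-yl]-2,2,5-trimethyl-1,3-dioxane-4,6-dione
Product: 5 (1S,4S,5R)-4-methyl-2-oxabicyclo[3.2.1]oct-6-en-3-one, via carboxy lactone 4 (not isolated)
Conditions: pyridine, 115 °C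
Reagents that add atoms: none
Why: Intramolecular alcoholysis of the Meldrum's acid by the cis hydroxyl (loss of acetone) and decarboxylation of the malonic half-lactone should give the bridged lactone, whose enol is protonated on the exo face (anti to the C8=C8a bridge), leaving the C4 methyl equatorial, which is also the thermodynamically preferred epimer.

Step 3
Reactants: 5 (1S,4S,5R)-4-methyl-2-oxabicyclo[3.2.1]oct-6-en-3-one
Product: 6 (1S,4S,5R)-4-methyl-2-oxabicyclo[3.2.1]oct-6-en-3-ol
Conditions: DIBAL-H (1.1 equiv), CH2Cl2, −78 °C; aq. potassium sodium tartrate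
Reagents that add atoms: none
Why: Partial reduction of a lactone by DIBAL-H at low temperature should stop at the aluminium hemiacetal and give the lactol without touching any stereocentre of the skeleton.

Step 4
Reactants: 6 (1S,4S,5R)-4-methyl-2-oxabicyclo[3.2.1]oct-6-en-3-ol
Product: 7 (1S,4R)-4-[(2S,3S)-3-hydroxyhex-5-yn-2-yl]cyclopent-2-en-1-ol
Conditions: Zn dust, propargyl bromide, THF/sat. aq. NH4Cl, 0 °C → rt
Reagents that add atoms: propargyl bromide, BrCC#C
Why: Barbier propargylation of the open hydroxy-aldehyde form by allenylzinc bromide (SE2′) should give the homopropargylic alcohol, and Felkin–Anh addition anti to the cyclopentenyl group on C4 sets the 3,4-syn (3S) carbinol.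

Step 5
Reactants: 7 (1S,4R)-4-[(2S,3S)-3-hydroxyhex-5-yn-2-yl]cyclopent-2-en-1-ol
Product: 8 (1S,4R)-4-[(2S,3S)-3,7-dihydroxyhept-5-yn-2-yl]cyclopent-2-en-1-ol
Conditions: n-BuLi (3.2 equiv), THF, −78 → 0 °C; (CH2O)n, rt; aq. NH4Cl
Reagents that add atoms: paraformaldehyde (as formaldehyde), C=O
Why: After deprotonation of both hydroxyls and the terminal alkyne, only the lithium acetylide should add to formaldehyde (acetylide hydroxymethylation), which brings in C12 with its oxygen.

Step 6
Reactants: 8 (1S,4R)-4-[(2S,3S)-3,7-dihydroxyhept-5-yn-2-yl]cyclopent-2-en-1-ol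
Product: 9 (1S,4R)-4-[(2S,3S)-7-(tert-butyldimethylsilyloxy)-3-hydroxyhept-5-yn-2-yl]cyclopent-2-en-1-ol
Conditions: TBSCl (1.05 equiv), imidazole, CH2Cl2, −20 °C
Reagents that add atoms: tert-butyldimethylsilyl chloride, CC(C)(C)[Si](C)(C)Cl
Why: Silylation with a bulky chlorosilane is much faster at the primary propargylic hydroxyl than at the two secondary ones, so one equivalent should protect O12 selectively (steric differentiation in silyl ether formation).

Step 7
Reactants: 9 (1S,4R)-4-[(2S,3S)-7-(tert-butyldimethylsilyloxy)-3-hydroxyhept-5-yn-2-yl]cyclopent-2-en-1-ol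
Product: 11 (4R)-4-[(2S,3S)-7-(tert-butyldimethylsilyloxy)-3-(trimethylsilyloxy)hept-5-yn-2-yl]cyclopent-2-en-1-one, via hydroxy enone 10 (not isolated)
Conditions: MnO2, CH2Cl2, rt; filtration; TMSCl, imidazole, CH2Cl2, 0 °C
Reagents that add atoms: chlorotrimethylsilane, C[Si](C)(C)Cl
Why: MnO2 oxidises only the allylic C6 carbinol to the enone (chemoselective allylic oxidation), and the remaining C3 hydroxyl is silylated at once so that it cannot add to the enone in an intramolecular oxa-Michael reaction.

Step 8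
Reactants: 11 (4R)-4-[(2S,3S)-7-(tert-butyldimethylsilyloxy)-3-(trimethylsilyloxy)hept-5-yn-2-yl]cyclopent-2-en-1-one
Product: 12 (3aR,4E,6S,7S,7aR)-4-[1-(tert-butyldimethylsilyloxy)propan-2-ylidene]-7-methyl-2,6-bis(trimethylsilyloxy)-3a,4,5,6,7,7a-hexahydro-1H-indene
Conditions: Ni(cod)2 (10 mol %), Me2Zn (2.5 equiv), TMSCl (3 equiv), THF, 0 °C → rt
Reagents that add atoms: dimethylzinc, C[Zn]C; chlorotrimethylsilane, C[Si](C)(C)Cl
Why: Nickel-catalysed alkylative enone–alkyne–organozinc cyclisation, in which zerovalent nickel joins C1 of the alkyne to the enone β-carbon C8a on the face of C4a that carries the tether (6-exo-dig, hence cis ring fusion), zinc transfers methyl to the nickel-bound C11 with retention (syn addition across the alkyne, so CH3 is cis to C8a and the alkene is E), and the enolate is silylated on oxygen, which fixes the enol double bond between C6 and C8.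

Step 9
Reactants: 12 (3aR,4E,6S,7S,7aR)-4-[1-(tert-butyldimethylsilyloxy)propan-2-ylidene]-7-methyl-2,6-bis(trimethylsilyloxy)-3a,4,5,6,7,7a-hexahydro-1H-indene
Product: 14 (1E,3S,4S,4aR,8aR)-1-[1-(tert-butyldimethylsilyloxy)propan-2-ylidene]-4,7-dimethyl-3-(trimethylsilyloxy)-1,2,3,4,4a,5,6,8a-octahydronaphthalen-6-one, via cyclopropane adduct 13 (not isolated)
Conditions: CH3CHCl2 (3 equiv), n-BuLi (2.5 equiv), Et2O, −40 → −20 °C; then toluene, solid NaHCO3, 100 °C
Reagents that add atoms: 1,1-dichloroethane, CC(Cl)Cl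
Why: n-BuLi converts 1,1-dichloroethane into chloro(methyl)carbene, which adds as an electrophile to the C6=C8 enol ether, and on heating the adducts with chlorine endo open by disrotatory two-electron electrocyclic cleavage of the C6–C8 bond with loss of chloride, pushed by the siloxy oxygen, the siloxyallyl cation collapsing to the C6 ketone, the C7=C8 double bond and Me3SiCl. The closest known reaction type is the halocarbene ring enlargement of cyclic silyl enol ethers to 2-halo- or 2-methylcycloalk-2-enones, itself a case of the cyclopropyl halide to allyl cation opening. The only ring closed is the cyclopropane (concerted [2+1] addition); ring A is not closed at all but results when the bond shared by the three- and five-membered rings breaks, so that C7 becomes the sixth ring atom. No stereocentre is created: the three cyclopropane centres are erased, so both faces of carbene attack converge on one enone, and C3, C4, C4a and C8a are spectators. The step needs chemoselectivity for the enol ether over the tetrasubstituted C1=C11 alkene, which the oxygen donor on C6 and the hindered, inductively deactivated surroundings of C1=C11 should secure, and regioselectivity of insertion, which is fixed because step 8 placed the enol double bond towards C8 and not C5. Endo placement of chlorine, required for opening inside a five-membered ring, is favoured because the larger methyl group avoids the concave side.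

Step 10
Reactants: 14 (1E,3S,4S,4aR,8aR)-1-[1-(tert-butyldimethylsilyloxy)propan-2-ylidene]-4,7-dimethyl-3-(trimethylsilyloxy)-1,2,3,4,4a,5,6,8a-octahydronaphthalen-6-one
Product: 16 (1E,3S,4S,4aR,6S,8aR)-1-[1-(tert-butyldimethylsilyloxy)propan-2-ylidene]-4,7-dimethyl-1,2,3,4,4a,5,6,8a-octahydronaphthalene-3,6-diol, via silyl ether alcohol 15 (not isolated)
Conditions: NaBH4, CeCl3·7H2O, MeOH, −78 °C; then aq. citric acid, 0 °C
Reagents that add atoms: none
Why: Luche 1,2-reduction, in which hydride should attack C6 on the convex face of the cis-fused bicycle (the face of H4a and H8a, anti to the axial C4a–C4 bond) to give the 6S carbinol cis to ring B, the acidic work-up then removing the trimethylsilyl ether.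

Step 11
Reactants: 16 (1E,3S,4S,4aR,6S,8aR)-1-[1-(tert-butyldimethylsilyloxy)propan-2-ylidene]-4,7-dimethyl-1,2,3,4,4a,5,6,8a-octahydronaphthalene-3,6-diol
Product: 17 (1E,3S,4S,4aR,6S,8aR)-1-[1-(tert-butyldimethylsilyloxy)propan-2-ylidene]-4,7-dimethyl-1,2,3,4,4a,5,6,8a-octahydronaphthalene-3,6-diyl diacetate
Conditions: Ac2O, pyridine, DMAP (cat.), CH2Cl2, rt
Reagents that add atoms: acetic anhydride, CC(=O)OC(C)=O
Why: DMAP-catalysed acyl transfer should esterify both secondary hydroxyls without affecting any stereocentre.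

Step 12
Reactants: 17 (1E,3S,4S,4aR,6S,8aR)-1-[1-(tert-butyldimethylsilyloxy)propan-2-ylidene]-4,7-dimethyl-1,2,3,4,4a,5,6,8a-octahydronaphthalene-3,6-diyl diacetate
Product: 18 (1E,3S,4S,4aR,6S,8aR)-1-(1-hydroxypropan-2-ylidene)-4,7-dimethyl-1,2,3,4,4a,5,6,8a-octahydronaphthalene-3,6-diyl diacetate
Conditions: HF·pyridine, pyridine, THF, 0 °C → rt
Reagents that add atoms: none
Why: Fluoride-induced cleavage of the Si–O bond (desilylation) under buffered conditions should free the primary allylic alcohol and leave the acetates and the allylic systems untouched.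

Step 13
Reactants: 18 (1E,3S,4S,4aR,6S,8aR)-1-(1-hydroxypropan-2-ylidene)-4,7-dimethyl-1,2,3,4,4a,5,6,8a-octahydronaphthalene-3,6-diyl diacetate
Product: 19 (1E,3S,4S,4aR,6S,8aR)-1-[1-(formyloxy)propan-2-ylidene]-4,7-dimethyl-1,2,3,4,4a,5,6,8a-octahydronaphthalene-3,6-diyl diacetate (CNP0262962.2)
Conditions: AcOCHO, pyridine, CH2Cl2, −20 → 0 °C
Reagents that add atoms: acetic formic anhydride, CC(=O)OC=O
Why: The mixed anhydride transfers its more electrophilic formyl group to the primary allylic alcohol (O-formylation), which should give the formate without acetate scrambling.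

**Compound list**

1 | (1S,4R)-cis-4-acetoxycyclopent-2-en-1-ol | O[C@H]1C[C@@H](OC(C)=O)C=C1 | starting material
2 | 2,2,5-trimethyl-1,3-dioxane-4,6-dione (methyl Meldrum's acid) | CC1C(=O)OC(C)(C)OC1=O | starting material
3 | 5-[(1R,4S)-4-hydroxycyclopent-2-en-1-yl]-2,2,5-trimethyl-1,3-dioxane-4,6-dione | O[C@H]1C[C@@H](C2(C)C(=O)OC(C)(C)OC2=O)C=C1 | intermediate
4 | (1S,5R)-4-methyl-3-oxo-2-oxabicyclo[3.2.1]oct-6-ene-4-carboxylic acid (both C4 epimers; not isolated) | CC1(C(O)=O)C(=O)O[C@H]2C[C@@H]1C=C2 | intermediate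
5 | (1S,4S,5R)-4-methyl-2-oxabicyclo[3.2.1]oct-6-en-3-one | C[C@@H]1C(=O)O[C@H]2C[C@@H]1C=C2 | intermediate
6 | (1S,4S,5R)-4-methyl-2-oxabicyclo[3.2.1]oct-6-en-3-ol (lactol, both anomers) | C[C@@H]1C(O)O[C@H]2C[C@@H]1C=C2 | intermediate
7 | (1S,4R)-4-[(2S,3S)-3-hydroxyhex-5-yn-2-yl]cyclopent-2-en-1-ol | O[C@H]1C[C@@H]([C@H](C)[C@@H](O)CC#C)C=C1 | intermediate
8 | (1S,4R)-4-[(2S,3S)-3,7-dihydroxyhept-5-yn-2-yl]cyclopent-2-en-1-ol | O[C@H]1C[C@@H]([C@H](C)[C@@H](O)CC#CCO)C=C1 | intermediate
9 | (1S,4R)-4-[(2S,3S)-7-(tert-butyldimethylsilyloxy)-3-hydroxyhept-5-yn-2-yl]cyclopent-2-en-1-ol | O[C@H]1C[C@@H]([C@H](C)[C@@H](O)CC#CCO[Si](C)(C)C(C)(C)C)C=C1 | intermediate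
10 | (4R)-4-[(2S,3S)-7-(tert-butyldimethylsilyloxy)-3-hydroxyhept-5-yn-2-yl]cyclopent-2-en-1-one (not isolated) | O=C1C[C@@H]([C@H](C)[C@@H](O)CC#CCO[Si](C)(C)C(C)(C)C)C=C1 | intermediate
11 | (4R)-4-[(2S,3S)-7-(tert-butyldimethylsilyloxy)-3-(trimethylsilyloxy)hept-5-yn-2-yl]cyclopent-2-en-1-one | O=C1C[C@@H]([C@H](C)[C@@H](O[Si](C)(C)C)CC#CCO[Si](C)(C)C(C)(C)C)C=C1 | intermediate
12 | (3aR,4E,6S,7S,7aR)-4-[1-(tert-butyldimethylsilyloxy)propan-2-ylidene]-7-methyl-2,6-bis(trimethylsilyloxy)-3a,4,5,6,7,7a-hexahydro-1H-indene (cis-fused) | C[Si](C)(C)OC1C[C@H]2[C@H](C)[C@@H](O[Si](C)(C)C)C/C(=C(/C)CO[Si](C)(C)C(C)(C)C)[C@H]2C=1 | intermediate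
13 | chloro(methyl)cyclopropane adduct of 12: C(Cl)(CH3) bridging C6 and C8, siloxy group on C6 (cyclopropane diastereomers; not isolated) | C[Si](C)(C)OC12C[C@H]3[C@H](C)[C@@H](O[Si](C)(C)C)C/C(=C(/C)CO[Si](C)(C)C(C)(C)C)[C@H]3C1C2(C)Cl | intermediate
14 | (1E,3S,4S,4aR,8aR)-1-[1-(tert-butyldimethylsilyloxy)propan-2-ylidene]-4,7-dimethyl-3-(trimethylsilyloxy)-1,2,3,4,4a,5,6,8a-octahydronaphthalen-6-one (ring A enone) | O=C1C[C@H]2[C@H](C)[C@@H](O[Si](C)(C)C)C/C(=C(/C)CO[Si](C)(C)C(C)(C)C)[C@H]2C=C1C | intermediate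
15 | (1E,3S,4S,4aR,6S,8aR)-1-[1-(tert-butyldimethylsilyloxy)propan-2-ylidene]-4,7-dimethyl-3-(trimethylsilyloxy)-1,2,3,4,4a,5,6,8a-octahydronaphthalen-6-ol (not isolated) | O[C@H]1C[C@H]2[C@H](C)[C@@H](O[Si](C)(C)C)C/C(=C(/C)CO[Si](C)(C)C(C)(C)C)[C@H]2C=C1C | intermediate
16 | (1E,3S,4S,4aR,6S,8aR)-1-[1-(tert-butyldimethylsilyloxy)propan-2-ylidene]-4,7-dimethyl-1,2,3,4,4a,5,6,8a-octahydronaphthalene-3,6-diol | O[C@H]1C[C@H]2[C@H](C)[C@@H](O)C/C(=C(/C)CO[Si](C)(C)C(C)(C)C)[C@H]2C=C1C | intermediate
17 | (1E,3S,4S,4aR,6S,8aR)-1-[1-(tert-butyldimethylsilyloxy)propan-2-ylidene]-4,7-dimethyl-1,2,3,4,4a,5,6,8a-octahydronaphthalene-3,6-diyl diacetate | CC(=O)O[C@H]1C[C@H]2[C@H](C)[C@@H](OC(C)=O)C/C(=C(/C)CO[Si](C)(C)C(C)(C)C)[C@H]2C=C1C | intermediate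
18 | (1E,3S,4S,4aR,6S,8aR)-1-(1-hydroxypropan-2-ylidene)-4,7-dimethyl-1,2,3,4,4a,5,6,8a-octahydronaphthalene-3,6-diyl diacetate | CC(=O)O[C@H]1C[C@H]2[C@H](C)[C@@H](OC(C)=O)C/C(=C(/C)CO)[C@H]2C=C1C | intermediate
19 | (1E,3S,4S,4aR,6S,8aR)-1-[1-(formyloxy)propan-2-ylidene]-4,7-dimethyl-1,2,3,4,4a,5,6,8a-octahydronaphthalene-3,6-diyl diacetate (CNP0262962.2) | CC(=O)O[C@H]1C[C@H]2[C@H](C)[C@@H](OC(C)=O)C/C(=C(/C)COC=O)[C@H]2C=C1C | target

**Step count and risks**

Total step count: 13. Longest linear sequence: 13 steps (from 1).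

Steps most likely to fail, riskiest first:

1. Step 9 (ring enlargement). What may go wrong: loss of chemoselectivity, the carbene adding also to the C1=C11 alkene, and carbene addition with chlorine exo, which gives cyclopropanes that cannot open. Fallback, from 12 back to 16: the enol ether of 12 is cyclopropanated with the zinc carbenoid from Et2Zn and CH2I2 (Simmons–Smith conditions, selective for enol ethers) to the siloxycyclopropane F1. FeCl3 in DMF opens F1 by alkoxy-radical β-scission of the shared C6–C8 bond and chlorine transfer (oxidative ring enlargement of siloxycyclopropanes) to the β-chloro ketone F2, the C3 silyl ether being lost on acidic work-up. NaOAc in MeOH eliminates HCl to the des-methyl enone F3, I2/pyridine gives the α-iodo enone F4, and Suzuki–Miyaura coupling with MeB(OH)2 (PdCl2(dppf), K3PO4) installs the C7 methyl to give the hydroxy enone F5, which the conditions of step 10 reduce to 16.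

2. Step 8 (alkylative cyclisation). What may go wrong: direct conjugate transfer of methyl from zinc to the enone before the alkyne is engaged, or slow six-membered oxidative cyclisation leading to oligomerisation. Fallback, from 9 back to 12: alkoxide-directed, Fe(acac)3-catalysed syn-carbomagnesiation of the alkyne of 9 with MeMgBr (methyl to C11, magnesium to C1 in a five-membered chelate with O3) and quench with Me3SnCl should give the vinylstannane diol F6. MnO2 then gives the stannyl hydroxy enone F7, and TMSCl/imidazole its trimethylsilyl ether F8. CuCl in DMF (tin-to-copper exchange, then intramolecular conjugate addition of the alkenylcopper to the enone) with TMSCl/Et3N trapping of the enolate returns 12.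

3. Step 4 (propargylation). What may go wrong: poor facial selectivity at the aldehyde (weak Felkin preference), and some attack through the wrong end of the allenylzinc. Fallback, from 6 back to 7: substrate control is replaced by reagent control. The lactol is treated with a stoichiometric enantiopure B-allenyl-10-(trimethylsilyl)-9-borabicyclo[3.3.2]decane (the antipode that reinforces the Felkin sense), whose closed six-membered boron transition state fixes both the propargyl regiochemistry and the C3 configuration; no new compound is formed (F0).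

Further compounds
F1 | step 9 | siloxycyclopropane from 12, CH2 bridging C6 and C8 (cyclopropane diastereomers) | C[Si](C)(C)OC12C[C@H]3[C@H](C)[C@@H](O[Si](C)(C)C)C/C(=C(/C)CO[Si](C)(C)C(C)(C)C)[C@H]3C1C2
F2 | step 9 | β-chloro ketone: six-membered ring A with C6=O, C7H2 and C8HCl, free C3 hydroxyl, ring B as in 12 | O=C1C[C@H]2[C@H](C)[C@@H](O)C/C(=C(/C)CO[Si](C)(C)C(C)(C)C)[C@H]2C(Cl)C1
F3 | step 9 | des-methyl enone: analogue of 14 without the C7 methyl and with free C3 hydroxyl | O=C1C[C@H]2[C@H](C)[C@@H](O)C/C(=C(/C)CO[Si](C)(C)C(C)(C)C)[C@H]2C=C1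
F4 | step 9 | α-iodo enone: F3 with iodine on C7 | O=C1C[C@H]2[C@H](C)[C@@H](O)C/C(=C(/C)CO[Si](C)(C)C(C)(C)C)[C@H]2C=C1I
F5 | step 9 | hydroxy enone: analogue of 14 with free C3 hydroxyl | O=C1C[C@H]2[C@H](C)[C@@H](O)C/C(=C(/C)CO[Si](C)(C)C(C)(C)C)[C@H]2C=C1C
F6 | step 8 | vinylstannane diol: (1S,4R)-4-[(2S,3S,5E)-7-(tert-butyldimethylsilyloxy)-3-hydroxy-6-methyl-5-(trimethylstannyl)hept-5-en-2-yl]cyclopent-2-en-1-ol | O[C@H]1C[C@@H]([C@H](C)[C@@H](O)C/C(=C(/C)CO[Si](C)(C)C(C)(C)C)[Sn](C)(C)C)C=C1
F7 | step 8 | stannyl hydroxy enone: cyclopent-2-en-1-one from F6 | O=C1C[C@@H]([C@H](C)[C@@H](O)C/C(=C(/C)CO[Si](C)(C)C(C)(C)C)[Sn](C)(C)C)C=C1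
F8 | step 8 | trimethylsilyl ether of F7 at O3 | O=C1C[C@@H]([C@H](C)[C@@H](O[Si](C)(C)C)C/C(=C(/C)CO[Si](C)(C)C(C)(C)C)[Sn](C)(C)C)C=C1
F0 | step 4 | none | none
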